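**Plan**
Retrosynthesis: the seven benzyl ethers and the C4 carbonyl of unit 1 (kept as a silylated carbinol) come off first. Ring C of unit 2 is then cut at O1–C2 (oxa-Michael), Cα–Cβ (Claisen–Schmidt) and aryl–acetyl (Stille). The key cut is O1–C8a of ring C of unit 1, and the open chain left is cut at C4–C4a (aryl Grignard plus aldehyde) and C2–C3 (aldol).
Forward: a phloroglucinol-derived arylacetic acid (future ring A of unit 2) is loaded on an oxazolidinone, joined to ring B by a syn aldol and to the bromo ring A by Grignard addition. Ring C of unit 1 closes by aryl C–O coupling, ring C of unit 2 is then built on the pendant ring, C4 is oxidised and the benzyl ethers are hydrogenolysed.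
Stereochemistry: the cis (2R,3R) pair of unit 1 comes from the auxiliary-controlled boron aldol and passes unchanged through the C–O coupling. The (2S) centre of unit 2 comes from a catalyst-controlled oxa-Michael closure. The C4 carbinol centre is transient.
Enabling feature: in ring C of unit 1, O1 links aromatic C8a to the benzylic stereocentre C2, whose cis partner C3 lies α to C4. With C4 held as a carbinol there is neither a C3 enolate nor a C2 phenoxide elimination, so O1–C8a can be made last without touching C2 or C3.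

Key step: step 14

Numbering: unit 1 is the C3-linked flavanone with the catechol ring B, unit 2 the C8-linked flavanone with the 4-hydroxyphenyl ring; flavanone numbering is used for both, also in open-chain precursors.
Assumption: the configuration of the transient C4 carbinol of unit 1 is immaterial because step 22 oxidises it; the epimer expected from Felkin–Anh addition (1,3-anti to the C2 oxygen) is drawn, and its epimer would converge on the same ketone.
Abbreviations in names: ArP = 4-(benzyloxy)-2,6-bis(methoxymethoxy)phenyl; ArB = 3,4-bis(benzyloxy)phenyl; ArA = 2,4-bis(benzyloxy)-6-bromophenyl; CHR = (2R,3R,4R)-5,7-bis(benzyloxy)-2-[3,4-bis(benzyloxy)phenyl]-4-[(tert-butyldimethylsilyl)oxy]chroman-3-yl (2,3-cis and 3,4-cis); Bn = benzyl; MOM = methoxymethyl; TES = triethylsilyl; TBS = tert-butyldimethylsilyl.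

**Route**

Step 1
Reactants: 1 phloroglucinol
Product: 2 3,5-bis(methoxymethoxy)phenol
Conditions: MOMCl (2 equiv), i-Pr2NEt, DMF, 0 °C to rt
Reagents that add atoms: chloromethyl methyl ether, COCCl
Why: Statistical Williamson-type O-alkylation of the symmetric triphenol with two equivalents of the chloromethyl ether should give the bis-acetal as the main separable fraction, the mono- and tris-ethers being removed by chromatography.

Step 2
Reactants: 2 3,5-bis(methoxymethoxy)phenol
Product: 3 1-(benzyloxy)-3,5-bis(methoxymethoxy)benzene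
Conditions: BnBr, K2CO3, DMF, rt
Reagents that add atoms: benzyl bromide, BrCc1ccccc1
Why: Williamson etherification of the remaining phenol is routine and marks the oxygen that becomes the 5-OH of unit 2 with the group that lasts until the final hydrogenolysis.

Step 3
Reactants: 3 1-(benzyloxy)-3,5-bis(methoxymethoxy)benzene
Product: 5 2-ArP-ethan-1-ol, via aryllithium 4 (not isolated)
Conditions: n-BuLi, THF, 0 °C; then oxirane, −78 °C to rt; then H2O
Reagents that add atoms: oxirane, C1CO1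
Why: Directed ortho-metalation should occur at the position flanked by the two coordinating methoxymethoxy groups, and the aryllithium then opens the epoxide to install the two-carbon chain.

Step 4
Reactants: 5 2-ArP-ethan-1-ol
Product: 7 ArP-acetic acid, via arylacetaldehyde 6 (not isolated)
Conditions: TEMPO (cat.), PhI(OAc)2, MeCN/H2O, rt
Reagents that add atoms: water, O
Why: The oxoammonium (TEMPO/PhI(OAc)2) oxidation takes a primary alcohol through the aldehyde hydrate to the acid under near-neutral conditions that leave acetal and benzyl ethers intact.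

Step 5
Reactants: 7 ArP-acetic acid; 8 (R)-4-benzyl-2-oxazolidinone
Product: 10 (4R)-4-benzyl-3-(ArP-acetyl)-1,3-oxazolidin-2-one, via mixed pivalic anhydride 9 (not isolated)
Conditions: t-BuCOCl, Et3N, THF, −20 °C; then 8, LiCl, rt
Reagents that add atoms: none
Why: N-acylation of the auxiliary through the mixed anhydride under LiCl/Et3N activation is the standard mild entry to arylacetyl imides.

Step 6
Reactants: 10 (4R)-4-benzyl-3-(ArP-acetyl)-1,3-oxazolidin-2-one; 11 3,4-bis(benzyloxy)benzaldehyde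
Product: 14 (4R)-4-benzyl-3-[(2R,3R)-2-ArP-3-ArB-3-hydroxypropanoyl]-1,3-oxazolidin-2-one, via boron enolate 12 (not isolated), via boron aldolate 13 (not isolated)
Conditions: Bu2BOTf, i-Pr2NEt, CH2Cl2, −78 to 0 °C; 11, −78 to 0 °C; then H2O2, MeOH, pH 7 buffer, 0 °C
Reagents that add atoms: none
Why: In this Evans syn aldol the Z boron enolate adds through a Zimmerman–Traxler chair on the face away from the benzyl group of the (R) auxiliary, which sets the (2R,3R) syn pair that becomes C3 and C2 of unit 1.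

Step 7
Reactants: 14 syn aldol imide
Product: 15 (4R)-4-benzyl-3-[(2R,3R)-2-ArP-3-ArB-3-(TES-oxy)propanoyl]-1,3-oxazolidin-2-one
Conditions: TESCl, imidazole, DMAP (cat.), DMF, rt
Reagents that add atoms: chlorotriethylsilane, CC[Si](Cl)(CC)CC
Why: Silylation of the benzylic aldol hydroxyl blocks retro-aldol cleavage and installs a silyl ether that can later be removed beside a tert-butyldimethylsilyl ether.

Step 8
Reactants: 15 TES-protected imide
Product: 16 (2S,3R)-2-ArP-3-ArB-3-(TES-oxy)propan-1-ol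
Conditions: LiBH4, MeOH (1 equiv), THF, 0 °C
Reagents that add atoms: none
Why: Hydride reduction cleaves the N-acyl oxazolidinone to the primary alcohol and returns the auxiliary without touching either stereocentre.

Step 9
Reactants: 16 (2S,3R)-2-ArP-3-ArB-3-(TES-oxy)propan-1-ol
Product: 17 (2R,3R)-2-ArP-3-ArB-3-(TES-oxy)propanal
Conditions: Dess–Martin periodinane, NaHCO3, CH2Cl2, 0 °C; used at once
Reagents that add atoms: none
Why: Buffered Dess–Martin oxidation should give the α-aryl aldehyde without epimerisation, helped by the twisted 2,6-disubstituted aryl group that stabilises an enol poorly.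

Step 10
Reactants: 18 1,3-bis(benzyloxy)-5-bromobenzene
Product: 19 1,5-bis(benzyloxy)-3-bromo-2-iodobenzene
Conditions: N-iodosuccinimide, CF3CO2H (cat.), MeCN, 0 °C to rt
Reagents that add atoms: N-iodosuccinimide, O=C1CCC(=O)N1I
Why: Electrophilic aromatic iodination is expected para to one benzyloxy group and ortho to the other, next to bromine, because the site between the two benzyloxy groups is the more hindered one.

Step 11
Reactants: 17 (2R,3R)-2-ArP-3-ArB-3-(TES-oxy)propanal; 19 1,5-bis(benzyloxy)-3-bromo-2-iodobenzene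
Product: 21 (1R,2S,3R)-1-ArA-2-ArP-3-ArB-3-(TES-oxy)propan-1-ol, via arylmagnesium chloride 20 (not isolated)
Conditions: 19, i-PrMgCl·LiCl, THF, −30 °C; then 17, −30 to 0 °C
Reagents that add atoms: none
Why: Iodine–magnesium exchange is far faster at C–I than at C–Br and the ortho-bromoaryl Grignard is stable at −30 °C, and its 1,2-addition should follow Felkin–Anh control (ArP anti to the nucleophile, reinforced by 1,3-anti induction) to give the (1R) carbinol.

Step 12
Reactants: 21 (1R,2S,3R)-1-ArA-2-ArP-3-ArB-3-(TES-oxy)propan-1-ol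
Product: 22 (1R,2R,3R)-1-ArA-1-(TBS-oxy)-2-ArP-3-ArB-3-(TES-oxy)propane
Conditions: TBSOTf, 2,6-lutidine, CH2Cl2, −78 to 0 °C
Reagents that add atoms: tert-butyldimethylsilyl trifluoromethanesulfonate, CC(C)(C)[Si](C)(C)OS(=O)(=O)C(F)(F)F
Why: Silylation with the silyl triflate is strong enough for the congested benzylic hydroxyl at low temperature, where aryl methoxymethyl ethers are not attacked.

Step 13
Reactants: 22 bis-silyl ether
Product: 23 (1R,2R,3R)-3-ArA-2-ArP-1-ArB-3-(TBS-oxy)propan-1-ol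
Conditions: HF·pyridine, pyridine, THF, 0 °C
Reagents that add atoms: none
Why: Buffered fluoride desilylation removes the triethylsilyl ether much faster than the bulkier and more hindered tert-butyldimethylsilyl ether, so only the C2 hydroxyl is freed.

Step 14
Reactants: 23 (1R,2R,3R)-3-ArA-2-ArP-1-ArB-3-(TBS-oxy)propan-1-ol
Product: 24 (2R,3R,4R)-5,7-bis(benzyloxy)-3-ArP-2-ArB-4-(TBS-oxy)chromane
Conditions: Pd(OAc)2 (5 mol%), 2-(di-tert-butylphosphino)-1,1'-binaphthyl (6 mol%), Cs2CO3, toluene, 70 °C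
Reagents that add atoms: none
Why: Zerovalent palladium formed in situ from Pd(OAc)2 and the phosphine inserts into the C8a–Br bond, Cs2CO3 deprotonates the coordinated C2 hydroxyl to give a seven-membered aryl(alkoxo) chelate of divalent palladium, and C–O reductive elimination forms O1–C8a. The closest known reaction type is the Buchwald–Hartwig-type intramolecular etherification of aryl bromides with secondary alcohols, which is established for chromans and flavans and proceeds with retention at the carbinol carbon. Ring C of unit 1 closes as a six-membered ring, formally by exo attack of oxygen on the sp2 carbon C8a with the bromide exocyclic. No stereocentre is created: C2 keeps its configuration because the C2–O bond is never broken, and C3 cannot epimerise because C4 is a silylated carbinol, so the syn aldol pair becomes the cis C2/C3 pair. The step needs C–O reductive elimination to outrun β-hydride elimination at C2–H, which the bulky electron-rich di-tert-butylphosphine favours, and it needs a single reactive hydroxyl, which the C4 silyl ether secures because a C4 alkoxide could only form a five-membered palladacycle and be oxidised. The bromide is meta to both benzyloxy groups, so oxidative addition is not retarded, and the weak insoluble base limits silyl migration while acetal and benzyl ethers stay inert.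

Step 15
Reactants: 24 key chromane
Product: 26 5-(benzyloxy)-2-CHR-benzene-1,3-diol, via bis(trimethylsilyl) ether 25 (not isolated)
Conditions: TMSOTf, 2,2'-bipyridyl, CH2Cl2, 0 °C to rt; then H2O
Reagents that add atoms: none
Why: Silyl triflate/2,2'-bipyridyl cleavage of aromatic methoxymethyl ethers runs through aryl silyl ethers in a buffered, non-protic medium, so the ionisable C4 silyloxy group and the benzyl ethers should survive where protic acid would ionise C4.

Step 16
Reactants: 26 5-(benzyloxy)-2-CHR-benzene-1,3-diol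
Product: 27 5-(benzyloxy)-4-iodo-2-CHR-benzene-1,3-diol
Conditions: I2 (1.0 equiv), NaHCO3, THF/H2O, 0 °C
Reagents that add atoms: iodine, II
Why: Electrophilic iodination under bicarbonate reacts through the phenoxide and is therefore selective for the free resorcinol ring, whose two open positions are equivalent, so one equivalent should give the mono-iodide ortho to a hydroxyl.

Step 17
Reactants: 27 5-(benzyloxy)-4-iodo-2-CHR-benzene-1,3-diol
Product: 29 1-[6-(benzyloxy)-2,4-dihydroxy-3-CHR-phenyl]ethan-1-one, via ethoxyvinyl arene 28 (not isolated)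
Conditions: Bu3Sn(C(OEt)=CH2), Pd(PPh3)4 (cat.), CuI (cat.), dioxane, 90 °C; then 0.1 M aq. oxalic acid, THF, 0 °C
Reagents that add atoms: tributyl(1-ethoxyvinyl)stannane, CCCC[Sn](CCCC)(CCCC)C(=C)OCC; water, O
Why: Stille coupling tolerates free phenols and the copper co-catalyst helps the ortho,ortho-disubstituted iodide, and the electron-rich enol ether is hydrolysed by very dilute acid, which should leave the C4 silyl ether un-ionised.

Step 18
Reactants: 29 1-[6-(benzyloxy)-2,4-dihydroxy-3-CHR-phenyl]ethan-1-one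
Product: 30 1-[4,6-bis(benzyloxy)-2-hydroxy-3-CHR-phenyl]ethan-1-one
Conditions: BnBr (1.05 equiv), K2CO3, acetone, 50 °C
Reagents that add atoms: benzyl bromide, BrCc1ccccc1
Why: In this Williamson etherification the hydroxyl ortho to the acetyl group is hydrogen-bonded and unreactive, so only the para hydroxyl is benzylated and the oxygen next to the inter-unit bond stays free to become O1 of unit 2.

Step 19
Reactants: 30 1-[4,6-bis(benzyloxy)-2-hydroxy-3-CHR-phenyl]ethan-1-one; 31 4-(benzyloxy)benzaldehyde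
Product: 32 (E)-1-[4,6-bis(benzyloxy)-2-hydroxy-3-CHR-phenyl]-3-[4-(benzyloxy)phenyl]prop-2-en-1-one
Conditions: KOH, EtOH/THF, rt; neutralised to pH 7
Reagents that add atoms: none
Why: Claisen–Schmidt condensation of the 2-hydroxyacetophenone with the non-enolisable aldehyde gives the (E)-2'-hydroxychalcone, and no stereocentre of unit 1 is acidic at the carbinol oxidation level.

Step 20
Reactants: 32 2'-hydroxychalcone
Product: 33 (2S)-5,7-bis(benzyloxy)-2-[4-(benzyloxy)phenyl]-8-CHR-chroman-4-one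
Conditions: cinchona-derived bifunctional thiourea (quinidine series, 10 mol%), toluene, rt
Reagents that add atoms: none
Why: Organocatalytic intramolecular oxa-Michael addition (6-endo-trig) of the 2'-phenol to the enone, with hydrogen-bond activation of the enone and general-base activation of the phenol, should close ring C of unit 2 under catalyst control, and the quinine-derived pseudoenantiomer would be used if the quinidine series gave the opposite facial sense.

Step 21
Reactants: 33 silylated bis-chromane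
Product: 34 (2S)-5,7-bis(benzyloxy)-2-[4-(benzyloxy)phenyl]-8-[(2R,3S,4R)-5,7-bis(benzyloxy)-2-ArB-4-hydroxychroman-3-yl]chroman-4-one
Conditions: Bu4NF, AcOH (1:1), THF, rt to 40 °C
Reagents that add atoms: none
Why: Acetic-acid-buffered fluoride desilylation avoids the basic conditions that would open the flavanone of unit 2 by retro-oxa-Michael reaction, and by this point no free phenol remains that could displace the C4 oxygen.

Step 22
Reactants: 34 C4 alcohol
Product: 35 (2R,3R)-5,7-bis(benzyloxy)-2-ArB-3-[(2S)-5,7-bis(benzyloxy)-2-[4-(benzyloxy)phenyl]-4-oxochroman-8-yl]chroman-4-one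
Conditions: Dess–Martin periodinane, NaHCO3, CH2Cl2, 0 °C to rt
Reagents that add atoms: none
Why: Dess–Martin oxidation turns the benzylic carbinol into the C4 ketone under buffered, non-enolising conditions, so the cis C2/C3 pair should be retained.

Step 23
Reactants: 35 heptabenzyl biflavanone
Product: 36 CNP0105436.1
Conditions: H2 (1 atm), Pd/C, EtOAc/MeOH, rt
Reagents that add atoms: none
Why: Neutral hydrogenolysis removes all seven benzyl ethers without acid or base, which is the safest condition for the epimerisable cis C3 centre and for both flavanone rings.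

**Compound list**
1 | phloroglucinol | Oc1cc(O)cc(O)c1 | starting material
2 | 3,5-bis(methoxymethoxy)phenol | COCOc1cc(O)cc(OCOC)c1 | intermediate
3 | 1-(benzyloxy)-3,5-bis(methoxymethoxy)benzene | COCOc1cc(OCc2ccccc2)cc(OCOC)c1 | intermediate
4 | [4-(benzyloxy)-2,6-bis(methoxymethoxy)phenyl]lithium (formed in situ) | [Li]c1c(OCOC)cc(OCc2ccccc2)cc1OCOC | intermediate
5 | 2-[4-(benzyloxy)-2,6-bis(methoxymethoxy)phenyl]ethan-1-ol | OCCc1c(OCOC)cc(OCc2ccccc2)cc1OCOC | intermediate
6 | [4-(benzyloxy)-2,6-bis(methoxymethoxy)phenyl]acetaldehyde (formed in situ) | O=CCc1c(OCOC)cc(OCc2ccccc2)cc1OCOC | intermediate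
7 | [4-(benzyloxy)-2,6-bis(methoxymethoxy)phenyl]acetic acid | OC(=O)Cc1c(OCOC)cc(OCc2ccccc2)cc1OCOC | intermediate
8 | (R)-4-benzyl-2-oxazolidinone | O=C1OC[C@@H](Cc2ccccc2)N1 | starting material
9 | mixed anhydride of 7 with pivalic acid (formed in situ) | CC(C)(C)C(=O)OC(=O)Cc1c(OCOC)cc(OCc2ccccc2)cc1OCOC | intermediate
10 | (4R)-4-benzyl-3-{[4-(benzyloxy)-2,6-bis(methoxymethoxy)phenyl]acetyl}-1,3-oxazolidin-2-one | O=C(Cc1c(OCOC)cc(OCc2ccccc2)cc1OCOC)N1C(=O)OC[C@H]1Cc1ccccc1 | intermediate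
11 | 3,4-bis(benzyloxy)benzaldehyde | O=Cc1ccc(OCc2ccccc2)c(OCc2ccccc2)c1 | starting material
12 | (Z)-dibutylboron enolate of 10 (formed in situ) | CCCCB(CCCC)O/C(=C\c1c(OCOC)cc(OCc2ccccc2)cc1OCOC)N1C(=O)OC[C@H]1Cc1ccccc1 | intermediate
13 | O-dibutylboryl aldolate of 14 (formed in situ) | COCOc1cc(OCc2ccccc2)cc(OCOC)c1[C@H]([C@@H](OB(CCCC)CCCC)c1ccc(OCc2ccccc2)c(OCc2ccccc2)c1)C(=O)N1C(=O)OC[C@H]1Cc1ccccc1 | intermediate
14 | (4R)-4-benzyl-3-[(2R,3R)-2-ArP-3-ArB-3-hydroxypropanoyl]-1,3-oxazolidin-2-one (syn aldol) | COCOc1cc(OCc2ccccc2)cc(OCOC)c1[C@H]([C@@H](O)c1ccc(OCc2ccccc2)c(OCc2ccccc2)c1)C(=O)N1C(=O)OC[C@H]1Cc1ccccc1 | intermediate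
15 | (4R)-4-benzyl-3-[(2R,3R)-2-ArP-3-ArB-3-(triethylsilyloxy)propanoyl]-1,3-oxazolidin-2-one | COCOc1cc(OCc2ccccc2)cc(OCOC)c1[C@H]([C@@H](O[Si](CC)(CC)CC)c1ccc(OCc2ccccc2)c(OCc2ccccc2)c1)C(=O)N1C(=O)OC[C@H]1Cc1ccccc1 | intermediate
16 | (2S,3R)-2-ArP-3-ArB-3-(triethylsilyloxy)propan-1-ol | COCOc1cc(OCc2ccccc2)cc(OCOC)c1[C@H]([C@@H](O[Si](CC)(CC)CC)c1ccc(OCc2ccccc2)c(OCc2ccccc2)c1)CO | intermediate
17 | (2R,3R)-2-ArP-3-ArB-3-(triethylsilyloxy)propanal | COCOc1cc(OCc2ccccc2)cc(OCOC)c1[C@H]([C@@H](O[Si](CC)(CC)CC)c1ccc(OCc2ccccc2)c(OCc2ccccc2)c1)C=O | intermediate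
18 | 1,3-bis(benzyloxy)-5-bromobenzene | Brc1cc(OCc2ccccc2)cc(OCc2ccccc2)c1 | starting material
19 | 1,5-bis(benzyloxy)-3-bromo-2-iodobenzene | Brc1cc(OCc2ccccc2)cc(OCc2ccccc2)c1I | intermediate
20 | [2,4-bis(benzyloxy)-6-bromophenyl]magnesium chloride (formed in situ) | Cl[Mg]c1c(Br)cc(OCc2ccccc2)cc1OCc1ccccc1 | intermediate
21 | (1R,2S,3R)-1-ArA-2-ArP-3-ArB-3-(triethylsilyloxy)propan-1-ol | COCOc1cc(OCc2ccccc2)cc(OCOC)c1[C@H]([C@@H](O[Si](CC)(CC)CC)c1ccc(OCc2ccccc2)c(OCc2ccccc2)c1)[C@@H](O)c1c(OCc2ccccc2)cc(OCc2ccccc2)cc1Br | intermediate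
22 | (1R,2R,3R)-1-ArA-1-(tert-butyldimethylsilyloxy)-2-ArP-3-ArB-3-(triethylsilyloxy)propane | COCOc1cc(OCc2ccccc2)cc(OCOC)c1[C@H]([C@@H](O[Si](CC)(CC)CC)c1ccc(OCc2ccccc2)c(OCc2ccccc2)c1)[C@@H](O[Si](C)(C)C(C)(C)C)c1c(OCc2ccccc2)cc(OCc2ccccc2)cc1Br | intermediate
23 | (1R,2R,3R)-3-ArA-2-ArP-1-ArB-3-(tert-butyldimethylsilyloxy)propan-1-ol (precursor of the key step) | COCOc1cc(OCc2ccccc2)cc(OCOC)c1[C@H]([C@@H](O)c1ccc(OCc2ccccc2)c(OCc2ccccc2)c1)[C@@H](O[Si](C)(C)C(C)(C)C)c1c(OCc2ccccc2)cc(OCc2ccccc2)cc1Br | intermediate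
24 | (2R,3R,4R)-5,7-bis(benzyloxy)-3-ArP-2-ArB-4-(tert-butyldimethylsilyloxy)chromane (product of the key step; 2,3-cis and 3,4-cis) | COCOc1cc(OCc2ccccc2)cc(OCOC)c1[C@H]1[C@@H](O[Si](C)(C)C(C)(C)C)c2c(OCc3ccccc3)cc(OCc3ccccc3)cc2O[C@H]1c1ccc(OCc2ccccc2)c(OCc2ccccc2)c1 | intermediate
25 | bis(trimethylsilyl) ether of 26 (formed in situ) | C[Si](C)(C)Oc1cc(OCc2ccccc2)cc(O[Si](C)(C)C)c1[C@H]1[C@@H](O[Si](C)(C)C(C)(C)C)c2c(OCc3ccccc3)cc(OCc3ccccc3)cc2O[C@H]1c1ccc(OCc2ccccc2)c(OCc2ccccc2)c1 | intermediate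
26 | 5-(benzyloxy)-2-CHR-benzene-1,3-diol | Oc1cc(OCc2ccccc2)cc(O)c1[C@H]1[C@@H](O[Si](C)(C)C(C)(C)C)c2c(OCc3ccccc3)cc(OCc3ccccc3)cc2O[C@H]1c1ccc(OCc2ccccc2)c(OCc2ccccc2)c1 | intermediate
27 | 5-(benzyloxy)-4-iodo-2-CHR-benzene-1,3-diol | Oc1c(I)c(OCc2ccccc2)cc(O)c1[C@H]1[C@@H](O[Si](C)(C)C(C)(C)C)c2c(OCc3ccccc3)cc(OCc3ccccc3)cc2O[C@H]1c1ccc(OCc2ccccc2)c(OCc2ccccc2)c1 | intermediate
28 | 5-(benzyloxy)-4-(1-ethoxyethenyl)-2-CHR-benzene-1,3-diol (formed in situ) | Oc1c(C(=C)OCC)c(OCc2ccccc2)cc(O)c1[C@H]1[C@@H](O[Si](C)(C)C(C)(C)C)c2c(OCc3ccccc3)cc(OCc3ccccc3)cc2O[C@H]1c1ccc(OCc2ccccc2)c(OCc2ccccc2)c1 | intermediate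
29 | 1-[6-(benzyloxy)-2,4-dihydroxy-3-CHR-phenyl]ethan-1-one | Oc1c(C(C)=O)c(OCc2ccccc2)cc(O)c1[C@H]1[C@@H](O[Si](C)(C)C(C)(C)C)c2c(OCc3ccccc3)cc(OCc3ccccc3)cc2O[C@H]1c1ccc(OCc2ccccc2)c(OCc2ccccc2)c1 | intermediate
30 | 1-[4,6-bis(benzyloxy)-2-hydroxy-3-CHR-phenyl]ethan-1-one | Oc1c(C(C)=O)c(OCc2ccccc2)cc(OCc2ccccc2)c1[C@H]1[C@@H](O[Si](C)(C)C(C)(C)C)c2c(OCc3ccccc3)cc(OCc3ccccc3)cc2O[C@H]1c1ccc(OCc2ccccc2)c(OCc2ccccc2)c1 | intermediate
31 | 4-(benzyloxy)benzaldehyde | O=Cc1ccc(OCc2ccccc2)cc1 | starting material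
32 | (E)-1-[4,6-bis(benzyloxy)-2-hydroxy-3-CHR-phenyl]-3-[4-(benzyloxy)phenyl]prop-2-en-1-one | Oc1c(C(=O)/C=C/c2ccc(OCc3ccccc3)cc2)c(OCc2ccccc2)cc(OCc2ccccc2)c1[C@H]1[C@@H](O[Si](C)(C)C(C)(C)C)c2c(OCc3ccccc3)cc(OCc3ccccc3)cc2O[C@H]1c1ccc(OCc2ccccc2)c(OCc2ccccc2)c1 | intermediate
33 | (2S)-5,7-bis(benzyloxy)-2-[4-(benzyloxy)phenyl]-8-CHR-chroman-4-one | O=C1C[C@@H](c2ccc(OCc3ccccc3)cc2)Oc2c1c(OCc1ccccc1)cc(OCc1ccccc1)c2[C@H]1[C@@H](O[Si](C)(C)C(C)(C)C)c2c(OCc3ccccc3)cc(OCc3ccccc3)cc2O[C@H]1c1ccc(OCc2ccccc2)c(OCc2ccccc2)c1 | intermediate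
34 | (2S)-5,7-bis(benzyloxy)-2-[4-(benzyloxy)phenyl]-8-[(2R,3S,4R)-5,7-bis(benzyloxy)-2-ArB-4-hydroxychroman-3-yl]chroman-4-one | O=C1C[C@@H](c2ccc(OCc3ccccc3)cc2)Oc2c1c(OCc1ccccc1)cc(OCc1ccccc1)c2[C@H]1[C@@H](O)c2c(OCc3ccccc3)cc(OCc3ccccc3)cc2O[C@H]1c1ccc(OCc2ccccc2)c(OCc2ccccc2)c1 | intermediate
35 | (2R,3R)-5,7-bis(benzyloxy)-2-ArB-3-{(2S)-5,7-bis(benzyloxy)-2-[4-(benzyloxy)phenyl]-4-oxochroman-8-yl}chroman-4-one | O=C1C[C@@H](c2ccc(OCc3ccccc3)cc2)Oc2c1c(OCc1ccccc1)cc(OCc1ccccc1)c2[C@H]1C(=O)c2c(OCc3ccccc3)cc(OCc3ccccc3)cc2O[C@H]1c1ccc(OCc2ccccc2)c(OCc2ccccc2)c1 | intermediate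
36 | CNP0105436.1, (2R,3R)-2-(3,4-dihydroxyphenyl)-3-[(2S)-5,7-dihydroxy-2-(4-hydroxyphenyl)-4-oxochroman-8-yl]-5,7-dihydroxychroman-4-one | O=C1C[C@@H](c2ccc(O)cc2)Oc2c1c(O)cc(O)c2[C@H]1C(=O)c2c(O)cc(O)cc2O[C@H]1c1ccc(O)c(O)c1 | target

**Step count and risks**
Total: 23 steps. Longest linear sequence: 22 steps (steps 1–9 and 11–23, from phloroglucinol); step 10 is a one-step side branch.

Risk 1, step 20: poor facial selectivity in the oxa-Michael closure, possibly eroded further by reversible ring opening, would leave C2 of unit 2 as a mixture. The fallback sets out from 30. Condensation with N,N-dimethylformamide dimethyl acetal (toluene, 90 °C) should give the (E)-dimethylaminoenone F1. F1 is then closed with loss of dimethylamine under mild catalysis (pyridinium p-toluenesulfonate or silica gel) to the chromone F2. A rhodium-catalysed asymmetric 1,4-addition of 4-(benzyloxy)phenylboronic acid follows, using [Rh(OH)(cod)]2 with the enantiomer of an electron-poor MeO-BIPHEP-type bisphosphine that delivers 2S. This sets C2 of unit 2 under catalyst control and rejoins the route at 33.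

Risk 2, step 11: enolisation of the α-aryl aldehyde by the hindered, basic aryl Grignard reagent could compete with 1,2-addition, leading to epimerisation at C3 or β-elimination of the silyloxy group. The fallback sets out from 14. Transamidation with AlMe3 and N,O-dimethylhydroxylamine hydrochloride should give the Weinreb amide F3 and release the auxiliary. Silylation with TESCl/imidazole gives its triethylsilyl ether F4. Addition of the arylmagnesium chloride 20 then stops at the aryl ketone F5, because the chelated tetrahedral intermediate does not enolise. An oxazaborolidine-catalysed borane reduction, with the catalyst enantiomer chosen for the (1R) carbinol, returns to 21.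

Risk 3, step 14: β-hydride elimination from the palladium alkoxide (oxidation at C2 with loss of bromine from ring A), or slow alkoxide binding at the congested carbinol, could stall ring closure. The fallback sets out from 23. A copper-catalysed halogen exchange (CuI, NaI, trans-N,N'-dimethylcyclohexane-1,2-diamine, dioxane, 110 °C) should give the aryl iodide F6. F6 is closed by an Ullmann-type intramolecular etherification (CuI, 3,4,7,8-tetramethyl-1,10-phenanthroline, Cs2CO3, toluene, 110 °C). The alkoxide of monovalent copper is much less prone to β-hydride loss and the C2–O bond is again untouched, and the route is rejoined at 24.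

**Further compounds**
F1 | step 20 | (E)-1-[4,6-bis(benzyloxy)-2-hydroxy-3-CHR-phenyl]-3-(dimethylamino)prop-2-en-1-one | Oc1c(C(=O)/C=C/N(C)C)c(OCc2ccccc2)cc(OCc2ccccc2)c1[C@H]1[C@@H](O[Si](C)(C)C(C)(C)C)c2c(OCc3ccccc3)cc(OCc3ccccc3)cc2O[C@H]1c1ccc(OCc2ccccc2)c(OCc2ccccc2)c1
F2 | step 20 | 5,7-bis(benzyloxy)-8-CHR-4H-chromen-4-one | O=C1C=COc2c1c(OCc1ccccc1)cc(OCc1ccccc1)c2[C@H]1[C@@H](O[Si](C)(C)C(C)(C)C)c2c(OCc3ccccc3)cc(OCc3ccccc3)cc2O[C@H]1c1ccc(OCc2ccccc2)c(OCc2ccccc2)c1
F3 | step 11 | (2R,3R)-2-ArP-3-ArB-3-hydroxy-N-methoxy-N-methylpropanamide | COCOc1cc(OCc2ccccc2)cc(OCOC)c1[C@H]([C@@H](O)c1ccc(OCc2ccccc2)c(OCc2ccccc2)c1)C(=O)N(C)OC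
F4 | step 11 | (2R,3R)-2-ArP-3-ArB-N-methoxy-N-methyl-3-(triethylsilyloxy)propanamide | COCOc1cc(OCc2ccccc2)cc(OCOC)c1[C@H]([C@@H](O[Si](CC)(CC)CC)c1ccc(OCc2ccccc2)c(OCc2ccccc2)c1)C(=O)N(C)OC
F5 | step 11 | (2R,3R)-1-ArA-2-ArP-3-ArB-3-(triethylsilyloxy)propan-1-one | COCOc1cc(OCc2ccccc2)cc(OCOC)c1[C@H]([C@@H](O[Si](CC)(CC)CC)c1ccc(OCc2ccccc2)c(OCc2ccccc2)c1)C(=O)c1c(OCc2ccccc2)cc(OCc2ccccc2)cc1Br
F6 | step 14 | (1R,2R,3R)-3-[2,4-bis(benzyloxy)-6-iodophenyl]-2-ArP-1-ArB-3-(tert-butyldimethylsilyloxy)propan-1-ol | COCOc1cc(OCc2ccccc2)cc(OCOC)c1[C@H]([C@@H](O)c1ccc(OCc2ccccc2)c(OCc2ccccc2)c1)[C@@H](O[Si](C)(C)C(C)(C)C)c1c(OCc2ccccc2)cc(OCc2ccccc2)cc1I
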